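**Retrosynthetic overview**
1. The MOM group is removed last. Before that, the dihydropyran ring is closed on the finished carbocycle by a palladium-catalysed [4+2] heteroannulation of (E)-penta-1,3-diene with the bromo-enone alcohol 15. This forms C4–C4a and O2–C3 and creates C3 and the E-propenyl group in one operation.
2. Enabling feature: in the pyran ring (C1, O2, C3, C4, C4a, C8a), C3 is both O-bound and allylic to the propenyl C=C, C4 is a CH2 that joins it to the sp2 carbon C4a, and C4a lies cis to C1H2–O2 across the C4a=C8a enone bond. This is the retron of a diene carbo-oxygenation by a (Z)-γ-hydroxy vinyl halide.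
3. 15 comes from the 1,3-dione 12 (haloformylation at C8a/C4a, then aldehyde reduction); 12 comes from enone 9 (β-oxygenation), and 9 from ketone 8.
4. C6 and C7 are set together by one desymmetrizing CBS reduction of the achiral 2-aroyloxy-2-methylcyclohexane-1,3-dione 6. The hindered tertiary orsellinate is made by oxidative C–O coupling, with the carboxylate as nucleophile, so no tertiary alcohol has to be acylated.
5. Ring order: the carbocycle is purchased as a six-membered dione; the pyran ring is formed last.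

Key step: step 10

Remark: ring atoms are numbered as in 1H-isochromene (C1, O2, C3, C4, C4a, C5 to C8, C8a); compounds 1, 4 and 16 are taken as purchasable.

**Route**

Step 1
Reactants: 1 2-hydroxy-4-methoxy-6-methylbenzoic acid (everninic acid)
Product: 3 4-methoxy-2-(methoxymethoxy)-6-methylbenzoic acid, via methoxymethyl ester 2 (not isolated)
Conditions: MOMCl (3 equiv), i-Pr2NEt (4 equiv), CH2Cl2, 0 to 40 °C; then LiOH, THF/H2O, rt; 1 M HCl to pH 4 at 0 °C
Reagents that add atoms: chloromethyl methyl ether, COCCl; lithium hydroxide, [Li+].[OH-] (oxygen of the regenerated acid OH)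
Why: Williamson-type O-alkylation of phenol and carboxylic acid, followed by saponification that should cleave only the labile acetal ester, the aryl MOM ether being stable to hydroxide.

Step 2
Reactants: 3 4-methoxy-2-(methoxymethoxy)-6-methylbenzoic acid (2.2 equiv); 4 2-methylcyclohexane-1,3-dione
Product: 6 2-methyl-1,3-dioxocyclohexan-2-yl 4-methoxy-2-(methoxymethoxy)-6-methylbenzoate, via bis(aroyloxy)iodobenzene 5 (not isolated)
Conditions: PhI(OAc)2 (1.1 equiv), PhCl, 50 °C, reduced pressure (AcOH stripped); then 4, MeCN, 0 °C to rt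
Reagents that add atoms: (diacetoxyiodo)benzene, CC(=O)OI(OC(C)=O)c1ccccc1 (its iodobenzene unit is held in 5 only)
Why: Ligand exchange on trivalent iodine followed by hypervalent-iodine α-acyloxylation of the enolized 2-substituted 1,3-dione should form the hindered tertiary ester with the carboxylate as nucleophile, and C7 stays prochiral.

Step 3
Reactants: 6 2-methyl-1,3-dioxocyclohexan-2-yl 4-methoxy-2-(methoxymethoxy)-6-methylbenzoate
Product: 7 (1S,2S)-2-hydroxy-1-methyl-6-oxocyclohexyl 4-methoxy-2-(methoxymethoxy)-6-methylbenzoate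
Conditions: (R)-2-methyl-CBS-oxazaborolidine (0.2 equiv), catecholborane (1.1 equiv), toluene/CH2Cl2, −78 °C; MeOH quench
Reagents that add atoms: none
Why: Corey–Bakshi–Shibata reduction run as an enantioselective desymmetrization of a 2,2-disubstituted cyclic 1,3-dione: hydride should add anti to the acyloxy group (polar Felkin–Anh and steric control, giving the cis hydroxy ester) and the (R)-catalyst should select the carbonyl that yields the (S)-carbinol with the quaternary carbon as the large group, so that C6 and C7 are fixed together as S,S.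

Step 4
Reactants: 7 (1S,2S)-2-hydroxy-1-methyl-6-oxocyclohexyl 4-methoxy-2-(methoxymethoxy)-6-methylbenzoate
Product: 8 (1S,2S)-2-acetoxy-1-methyl-6-oxocyclohexyl 4-methoxy-2-(methoxymethoxy)-6-methylbenzoate
Conditions: Ac2O (2 equiv), pyridine, DMAP (5 mol%), CH2Cl2, 0 °C to rt
Reagents that add atoms: acetic anhydride, CC(=O)OC(C)=O
Why: DMAP-catalysed acylation of the secondary alcohol, done at once so that the aroyl group has no free neighbour to migrate to.

Step 5
Reactants: 8 (1S,2S)-2-acetoxy-1-methyl-6-oxocyclohexyl 4-methoxy-2-(methoxymethoxy)-6-methylbenzoate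
Product: 9 (1S,6S)-6-acetoxy-1-methyl-2-oxocyclohex-3-en-1-yl 4-methoxy-2-(methoxymethoxy)-6-methylbenzoate
Conditions: IBX (1.5 equiv), 4-methoxypyridine N-oxide (1.5 equiv), DMSO, 25–40 °C
Reagents that add atoms: none
Why: IBX α,β-dehydrogenation of a ketone, which can give only the C8a=C4a enone because C7 is quaternary.

Step 6
Reactants: 9 (1S,6S)-6-acetoxy-1-methyl-2-oxocyclohex-3-en-1-yl 4-methoxy-2-(methoxymethoxy)-6-methylbenzoate
Product: 11 (1S,2S)-2-acetoxy-4-hydroxy-1-methyl-6-oxocyclohexyl 4-methoxy-2-(methoxymethoxy)-6-methylbenzoate, via β-boryl ketone 10 (not isolated)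
Conditions: B2pin2 (1.1 equiv), CuCl (5 mol%), DPEphos (5 mol%), NaOt-Bu (5 mol%), MeOH (2 equiv), THF, 0 °C to rt; then H2O2 (30% aq.), pH 7 phosphate buffer, 0 °C
Reagents that add atoms: bis(pinacolato)diboron, CC1(C)OB(OC1(C)C)B1OC(C)(C)C(C)(C)O1; hydrogen peroxide, OO
Why: Copper-catalysed conjugate borylation of the enone and oxidation of the C–B bond amount to a β-hydration, and the carbinol centre at C4a, formed as a mixture, is removed in step 7.

Step 7
Reactants: 11 (1S,2S)-2-acetoxy-4-hydroxy-1-methyl-6-oxocyclohexyl 4-methoxy-2-(methoxymethoxy)-6-methylbenzoate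
Product: 12 (1S,2S)-2-acetoxy-1-methyl-4,6-dioxocyclohexyl 4-methoxy-2-(methoxymethoxy)-6-methylbenzoate
Conditions: Dess–Martin periodinane (1.3 equiv), pyridine (3 equiv), CH2Cl2, 0 °C to rt
Reagents that add atoms: none
Why: Dess–Martin oxidation of a β-hydroxy ketone to the 1,3-dione under buffered, non-basic conditions that should leave the β-acetoxy group in place.

Step 8
Reactants: 12 (1S,2S)-2-acetoxy-1-methyl-4,6-dioxocyclohexyl 4-methoxy-2-(methoxymethoxy)-6-methylbenzoate
Product: 14 (1S,6S)-6-acetoxy-4-bromo-3-formyl-1-methyl-2-oxocyclohex-3-en-1-yl 4-methoxy-2-(methoxymethoxy)-6-methylbenzoate, via iminium bromide 13 (not isolated)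
Conditions: (bromomethylene)dimethyliminium bromide (2.2 equiv), 2,6-lutidine (2.5 equiv), CH2Cl2, 0 °C to rt; then aq. NaOAc, 0 °C
Reagents that add atoms: (bromomethylene)dimethyliminium bromide, C[N+](C)=CBr.[Br-]; water, O
Why: Vilsmeier–Haack–Arnold haloformylation of a cyclic 1,3-dione: C-formylation at C8a, then activation and bromide substitution at the less hindered C4a oxygen (the C8 carbonyl is shielded by the quaternary C7), and hydrolysis of the iminium salt to the aldehyde.

Step 9
Reactants: 14 (1S,6S)-6-acetoxy-4-bromo-3-formyl-1-methyl-2-oxocyclohex-3-en-1-yl 4-methoxy-2-(methoxymethoxy)-6-methylbenzoate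
Product: 15 (1S,6S)-6-acetoxy-4-bromo-3-(hydroxymethyl)-1-methyl-2-oxocyclohex-3-en-1-yl 4-methoxy-2-(methoxymethoxy)-6-methylbenzoate
Conditions: NaBH(OAc)3 (1.5 equiv), AcOH (2 equiv), THF, 0 °C to rt
Reagents that add atoms: none
Why: Chemoselective 1,2-reduction of the aldehyde by NaBH(OAc)3, a hydride donor that should spare the hindered conjugated C8 ketone and the vinylogous acyl bromide.

Step 10
Reactants: 15 (1S,6S)-6-acetoxy-4-bromo-3-(hydroxymethyl)-1-methyl-2-oxocyclohex-3-en-1-yl 4-methoxy-2-(methoxymethoxy)-6-methylbenzoate; 16 (3E)-penta-1,3-diene (5 equiv)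
Product: 17 (3S,6S,7S)-6-acetoxy-7-methyl-8-oxo-3-[(E)-prop-1-en-1-yl]-3,4,5,6,7,8-hexahydro-1H-isochromen-7-yl 4-methoxy-2-(methoxymethoxy)-6-methylbenzoate
Conditions: Pd(OAc)2 (5 mol%), BINOL-derived N,N-bis(1-phenylethyl)phosphoramidite (12 mol%; both antipodes are available and the one that gives 3S is taken), NaHCO3 (2 equiv), 1,4-dioxane, 60 °C, sealed vessel
Reagents that add atoms: none
Why: Proposed new method: zerovalent palladium (from Pd(OAc)2 and the phosphoramidite) inserts into the C4a–Br bond of the vinylogous acyl bromide, the vinylpalladium adds syn to the unsubstituted terminus of the diene to form the C4–C4a bond and a syn,syn π-allylpalladium that spans C3 and the two propenyl carbons, and the cis-disposed C1 oxygen then attacks C3 to form O2–C3 and release zerovalent palladium. The closest known reaction type is the Larock heteroannulation of 1,3-dienes by aryl and vinylic halides that carry a hydroxyl group, together with its phosphoramidite-controlled enantioselective version on o-iodobenzyl alcohols and o-iodoanilines; what is new is ligand-controlled stereoinduction with a β-bromo enone. The dihydropyran ring is closed by the C4–C4a bond (intermolecular carbopalladation) and the O2–C3 bond (intramolecular allylic etherification, six-membered and exo to the allyl unit, since attack at the far allyl terminus would need an eight-membered ring). C3 is set by the ligand, which selects the diene face in the migratory insertion, because a 1,3-disubstituted allyl cannot change face without losing its E geometry; the remote C6 and C7 centres should exert little bias, so the ligand antipode decides 3S against 3R. The E-propenyl group follows from the E-diene through the syn allyl. The step needs carbopalladation at CH2 and not at CHMe (secured by sterics), C–O capture and not β-hydride loss to a trienone (secured by the hydroxymethyl group held cis and next to the allyl), and survival of the C6 acetate (secured by the weak base NaHCO3).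

Step 11
Reactants: 17 (3S,6S,7S)-6-acetoxy-7-methyl-8-oxo-3-[(E)-prop-1-en-1-yl]-3,4,5,6,7,8-hexahydro-1H-isochromen-7-yl 4-methoxy-2-(methoxymethoxy)-6-methylbenzoate
Product: 18 (3S,6S,7S)-6-acetoxy-7-methyl-8-oxo-3-[(E)-prop-1-en-1-yl]-3,4,5,6,7,8-hexahydro-1H-isochromen-7-yl 2-hydroxy-4-methoxy-6-methylbenzoate (CNP0223989.1)
Conditions: TFA/CH2Cl2/H2O (5:94:1), 0 °C
Reagents that add atoms: none
Why: Acid-catalysed acetal cleavage of the MOM ether, which is activated by the ortho ester carbonyl and should cleave under conditions that spare the acetate, the allylic ether and the enone.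

**Compound list**
1 | 2-hydroxy-4-methoxy-6-methylbenzoic acid | Cc1cc(OC)cc(O)c1C(=O)O | starting material
2 | methoxymethyl 4-methoxy-2-(methoxymethoxy)-6-methylbenzoate | Cc1cc(OC)cc(OCOC)c1C(=O)OCOC | intermediate
3 | 4-methoxy-2-(methoxymethoxy)-6-methylbenzoic acid | Cc1cc(OC)cc(OCOC)c1C(=O)O | intermediate
4 | 2-methylcyclohexane-1,3-dione | CC1C(=O)CCCC1=O | starting material
5 | bis[4-methoxy-2-(methoxymethoxy)-6-methylbenzoyloxy]iodobenzene | Cc1cc(OC)cc(OCOC)c1C(=O)OI(OC(=O)c1c(C)cc(OC)cc1OCOC)c1ccccc1 | intermediate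
6 | 2-methyl-1,3-dioxocyclohexan-2-yl 4-methoxy-2-(methoxymethoxy)-6-methylbenzoate | CC1(OC(=O)c2c(C)cc(OC)cc2OCOC)C(=O)CCCC1=O | intermediate
7 | (1S,2S)-2-hydroxy-1-methyl-6-oxocyclohexyl 4-methoxy-2-(methoxymethoxy)-6-methylbenzoate | C1CC(=O)[C@@](C)(OC(=O)c2c(C)cc(OC)cc2OCOC)[C@@H](O)C1 | intermediate
8 | (1S,2S)-2-acetoxy-1-methyl-6-oxocyclohexyl 4-methoxy-2-(methoxymethoxy)-6-methylbenzoate | C1CC(=O)[C@@](C)(OC(=O)c2c(C)cc(OC)cc2OCOC)[C@@H](OC(C)=O)C1 | intermediate
9 | (1S,6S)-6-acetoxy-1-methyl-2-oxocyclohex-3-en-1-yl 4-methoxy-2-(methoxymethoxy)-6-methylbenzoate | C1=CC(=O)[C@@](C)(OC(=O)c2c(C)cc(OC)cc2OCOC)[C@@H](OC(C)=O)C1 | intermediate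
10 | (1S,2S)-2-acetoxy-1-methyl-6-oxo-4-(4,4,5,5-tetramethyl-1,3,2-dioxaborolan-2-yl)cyclohexyl 4-methoxy-2-(methoxymethoxy)-6-methylbenzoate (epimers at the boron-bearing carbon) | CC1(C)OB(OC1(C)C)C1CC(=O)[C@@](C)(OC(=O)c2c(C)cc(OC)cc2OCOC)[C@@H](OC(C)=O)C1 | intermediate
11 | (1S,2S)-2-acetoxy-4-hydroxy-1-methyl-6-oxocyclohexyl 4-methoxy-2-(methoxymethoxy)-6-methylbenzoate (epimers at the carbinol carbon) | OC1CC(=O)[C@@](C)(OC(=O)c2c(C)cc(OC)cc2OCOC)[C@@H](OC(C)=O)C1 | intermediate
12 | (1S,2S)-2-acetoxy-1-methyl-4,6-dioxocyclohexyl 4-methoxy-2-(methoxymethoxy)-6-methylbenzoate | O=C1CC(=O)[C@@](C)(OC(=O)c2c(C)cc(OC)cc2OCOC)[C@@H](OC(C)=O)C1 | intermediate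
13 | N-{[(4S,5S)-5-acetoxy-2-bromo-4-methyl-3-oxo-4-(aroyloxy)cyclohex-1-en-1-yl]methylidene}-N-methylmethanaminium bromide (aroyl = 4-methoxy-2-(methoxymethoxy)-6-methylbenzoyl) | BrC1=C(C=[N+](C)C)C(=O)[C@@](C)(OC(=O)c2c(C)cc(OC)cc2OCOC)[C@@H](OC(C)=O)C1.[Br-] | intermediate
14 | (1S,6S)-6-acetoxy-4-bromo-3-formyl-1-methyl-2-oxocyclohex-3-en-1-yl 4-methoxy-2-(methoxymethoxy)-6-methylbenzoate | BrC1=C(C=O)C(=O)[C@@](C)(OC(=O)c2c(C)cc(OC)cc2OCOC)[C@@H](OC(C)=O)C1 | intermediate
15 | (1S,6S)-6-acetoxy-4-bromo-3-(hydroxymethyl)-1-methyl-2-oxocyclohex-3-en-1-yl 4-methoxy-2-(methoxymethoxy)-6-methylbenzoate | BrC1=C(CO)C(=O)[C@@](C)(OC(=O)c2c(C)cc(OC)cc2OCOC)[C@@H](OC(C)=O)C1 | intermediate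
16 | (3E)-penta-1,3-diene | C=C/C=C/C | starting material
17 | (3S,6S,7S)-6-acetoxy-7-methyl-8-oxo-3-[(E)-prop-1-en-1-yl]-3,4,5,6,7,8-hexahydro-1H-isochromen-7-yl 4-methoxy-2-(methoxymethoxy)-6-methylbenzoate | C/C=C/[C@@H]1CC2=C(CO1)C(=O)[C@@](C)(OC(=O)c1c(C)cc(OC)cc1OCOC)[C@@H](OC(C)=O)C2 | intermediate
18 | (3S,6S,7S)-6-acetoxy-7-methyl-8-oxo-3-[(E)-prop-1-en-1-yl]-3,4,5,6,7,8-hexahydro-1H-isochromen-7-yl 2-hydroxy-4-methoxy-6-methylbenzoate | C/C=C/[C@@H]1CC2=C(CO1)C(=O)[C@@](C)(OC(=O)c1c(C)cc(OC)cc1O)[C@@H](OC(C)=O)C2 | target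

**Step count and risks**

Total step count: 11. Longest linear sequence: 11 steps (1 to 18; 4 and 16 enter as purchased materials).

Steps most likely to fail:

1. Step 10 (the proposed method). What may go wrong: β-hydride loss from the allylpalladium intermediate before C–O bond formation, weak facial discrimination in the diene insertion, or base-induced vinylogous elimination of the C6 acetate. Fallback (known chemistry only): it sets out from 9 and comes back at 17. Morita–Baylis–Hillman hydroxymethylation of 9 (aq. formaldehyde, imidazole, THF/H2O, rt) would give (1S,6S)-6-acetoxy-3-(hydroxymethyl)-1-methyl-2-oxocyclohex-3-en-1-yl 4-methoxy-2-(methoxymethoxy)-6-methylbenzoate F1. Iodoetherification of diene 16 with F1 and N-iodosuccinimide (CH2Cl2, −40 °C; iodine at the terminal CH2, oxygen at the allylic carbon) would give the iodo ether F2 as a pair of epimers at the ether carbon. A tin hydride radical cyclization of the Ueno–Stork type (Bu3SnH, AIBN, benzene, 80 °C, slow addition) would close the C4–C4a bond in the 6-endo mode onto the enone β-carbon and give the saturated bicyclic ketone F3. IBX dehydrogenation would restore the C4a=C8a bond, and 17 would be separated by chromatography from its 3R epimer F4, which is a diastereomer because C6 and C7 are already fixed.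

2. Step 8. What may go wrong: bromination at the hindered C8 oxygen or at both carbonyls, acid-induced loss of the MOM group, or formylation of the electron-rich aryl ring by excess reagent. Fallback: it sets out from 12 and comes back at 14 through 13. Condensation of 12 with N,N-dimethylformamide dimethyl acetal (toluene, rt) would give the isolable (1S,2S)-2-acetoxy-5-[(dimethylamino)methylidene]-1-methyl-4,6-dioxocyclohexyl 4-methoxy-2-(methoxymethoxy)-6-methylbenzoate F5 under neutral conditions. Oxalyl bromide (1.05 equiv, CH2Cl2, −20 °C) would then convert only the less hindered vinylogous amide carbonyl into the bromo iminium salt 13, which is hydrolysed to 14. C–C and C–Br bond formation are separated, and no free formylating agent or HBr meets the aryl ring.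

3. Step 3. What may go wrong: weak discrimination between the two enantiotopic carbonyls, hydride attack syn to the acyloxy group, over-reduction to the diol, or acyl migration to the new hydroxyl. Fallback: it sets out from 6 and comes back at 7. A ketoreductase (NADPH, glucose and glucose dehydrogenase for recycling, pH 7 buffer with DMSO) would be screened for the desymmetrizing mono-reduction, a known biocatalytic route for 2,2-disubstituted cyclic 1,3-diones; it makes no new compound.

Further compounds
F1 | step 10 | (1S,6S)-6-acetoxy-3-(hydroxymethyl)-1-methyl-2-oxocyclohex-3-en-1-yl 4-methoxy-2-(methoxymethoxy)-6-methylbenzoate | C1=C(CO)C(=O)[C@@](C)(OC(=O)c2c(C)cc(OC)cc2OCOC)[C@@H](OC(C)=O)C1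
F2 | step 10 | (1S,6S)-6-acetoxy-3-({[(3E)-1-iodopent-3-en-2-yl]oxy}methyl)-1-methyl-2-oxocyclohex-3-en-1-yl 4-methoxy-2-(methoxymethoxy)-6-methylbenzoate (epimers at the ether carbon) | C1=C(COC(CI)/C=C/C)C(=O)[C@@](C)(OC(=O)c2c(C)cc(OC)cc2OCOC)[C@@H](OC(C)=O)C1
F3 | step 10 | (6S,7S)-6-acetoxy-7-methyl-8-oxo-3-[(E)-prop-1-en-1-yl]octahydro-1H-isochromen-7-yl 4-methoxy-2-(methoxymethoxy)-6-methylbenzoate (mixture at C3, C4a and C8a) | C/C=C/C1CC2C(CO1)C(=O)[C@@](C)(OC(=O)c1c(C)cc(OC)cc1OCOC)[C@@H](OC(C)=O)C2
F4 | step 10 | (3R,6S,7S)-6-acetoxy-7-methyl-8-oxo-3-[(E)-prop-1-en-1-yl]-3,4,5,6,7,8-hexahydro-1H-isochromen-7-yl 4-methoxy-2-(methoxymethoxy)-6-methylbenzoate | C/C=C/[C@H]1CC2=C(CO1)C(=O)[C@@](C)(OC(=O)c1c(C)cc(OC)cc1OCOC)[C@@H](OC(C)=O)C2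
F5 | step 8 | (1S,2S)-2-acetoxy-5-[(dimethylamino)methylidene]-1-methyl-4,6-dioxocyclohexyl 4-methoxy-2-(methoxymethoxy)-6-methylbenzoate | O=C1C(=CN(C)C)C(=O)[C@@](C)(OC(=O)c2c(C)cc(OC)cc2OCOC)[C@@H](OC(C)=O)C1
F0 | step 3 | none | none
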